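**Retrosynthetic overview**
1. The exocyclic C=CH2 comes last, from the spiro ketone by carbonyl methylenation.
2. The spiro ketone comes from a tertiary 1-(cyclohexenyl)cyclopentanol by ring expansion: the CMe2 ring carbon shifts 1,2 onto the cyclohexenyl carbon (hydrogen-atom-transfer semipinacol). This forms six-membered ring A and the spiro centre and is the last ring event.
3. The carbinol comes from (R)-3-bromo-2,2-dimethylcyclopentanone plus the alkenyllithium of a 1-iodocyclohexene that already carries the trans tertiary-Br/secondary-Cl pair.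
4. Ring B (second ring) comes from a CoBr2(dppe)-catalysed [4+2] of isoprene and ethynyltrimethylsilane, then Shi epoxidation, chloride opening, iododesilylation and SN1 bromination, all on the monocycle.
5. The bromoketone comes from 2-methylcyclopentenone (first ring, purchased) by asymmetric methyl addition and a bromonium-triggered 1,2-methyl shift.

Assumption: reagents that deliver only hydrogen (water, silane) are not listed as atom-adding reagents; locants in the Why lines are those of each compound's own name.

**Step 1**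
Reactants: 1 2-methylcyclopent-2-en-1-one
Product: 2 (S)-1,2-dimethylcyclopent-2-en-1-ol
Conditions: ZnMe2 (2 equiv), Ti(OiPr)4 (1.2 equiv), chiral bis(camphorsulfonamido)cyclohexane diol ligand (5 mol %, enantiomer giving S), toluene/hexane, rt; then H2O
Reagents that add atoms: dimethylzinc, C[Zn]C
Why: Ti(OiPr)4-promoted catalytic asymmetric 1,2-addition of ZnMe2 to a 2-substituted cyclic enone (Walsh-type alkylation), in which the complex of the chiral ligand and Ti(OiPr)4 delivers methyl to one carbonyl face and sets the S carbinol centre that step 2 relays to the C–Br centre.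

**Step 2**
Reactants: 2 (S)-1,2-dimethylcyclopent-2-en-1-ol
Product: 3 (R)-3-bromo-2,2-dimethylcyclopentan-1-one
Conditions: NBS (1.1 equiv), CH2Cl2, −40 → 0 °C
Reagents that add atoms: N-bromosuccinimide, O=C1CCC(=O)N1Br
Why: Bromonium-induced semipinacol rearrangement, in which Br+ adds on the hydroxyl face and the methyl anti to the bromonium migrates from the carbinol carbon to the neighbouring carbon as the carbinol becomes C=O, so the gem-dimethyl carbon is built and the carbinol configuration is transferred stereospecifically to the new R C–Br centre.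

**Step 3**
Reactants: 4 isoprene; 5 ethynyltrimethylsilane
Product: 6 trimethyl(4-methylcyclohexa-1,4-dien-1-yl)silane
Conditions: CoBr2(dppe) (5 mol %), Zn (10 mol %), ZnI2 (10 mol %), CH2Cl2, rt
Reagents that add atoms: none
Why: CoBr2(dppe)-catalysed formal [4+2] cycloaddition of a terminal alkyne with a 1,3-diene (Hilt-type, dppe ligand) gives the 1,4-disubstituted cyclohexa-1,4-diene with silicon para to methyl; no stereocentre is formed.

**Step 4**
Reactants: 6 trimethyl(4-methylcyclohexa-1,4-dien-1-yl)silane
Product: 7 (1S,6R)-1-methyl-4-(trimethylsilyl)-7-oxabicyclo[4.1.0]hept-3-ene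
Conditions: D-fructose-derived Shi ketone (0.3 equiv), KHSO5 (as 2KHSO5·KHSO4·K2SO4, 1.4 equiv), K2CO3, Bu4NHSO4 (cat.), MeCN/(MeO)2CH2/aq. Na2B4O7 buffer (pH 10.5), 0 °C
Reagents that add atoms: potassium peroxymonosulfate, [K+].[O-]S(=O)(=O)OO
Why: Shi asymmetric epoxidation, in which the chiral dioxirane attacks the trialkyl-substituted alkene (the bulkier, less nucleophilic vinylsilane is spared) through the spiro transition state and sets both epoxide carbons in the facial sense known for 1-phenylcyclohexene.

**Step 5**
Reactants: 7 (1S,6R)-1-methyl-4-(trimethylsilyl)-7-oxabicyclo[4.1.0]hept-3-ene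
Product: 8 (1S,6S)-6-chloro-1-methyl-4-(trimethylsilyl)cyclohex-3-en-1-ol
Conditions: Li2CuCl4 (0.1 M in THF, 1.5 equiv), THF, 0 °C → rt; then H2O
Reagents that add atoms: dilithium tetrachlorocuprate, [Li+].[Li+].Cl[Cu-2](Cl)(Cl)Cl
Why: Regioselective SN2 epoxide opening by Li2CuCl4 at the less substituted carbon with inversion gives the trans chlorohydrin and sets the S C–Cl centre, leaving the tertiary C–O centre untouched.

**Step 6**
Reactants: 8 (1S,6S)-6-chloro-1-methyl-4-(trimethylsilyl)cyclohex-3-en-1-ol
Product: 9 (1S,6S)-6-chloro-4-iodo-1-methylcyclohex-3-en-1-ol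
Conditions: NIS (1.2 equiv), (CF3)2CHOH, 0 °C
Reagents that add atoms: N-iodosuccinimide, O=C1CCC(=O)N1I
Why: Electrophilic ipso-iododesilylation of a vinylsilane (β-silyl cation, then loss of silicon) replaces silicon by iodine at the same alkene carbon; no stereocentre is involved.

**Step 7**
Reactants: 9 (1S,6S)-6-chloro-4-iodo-1-methylcyclohex-3-en-1-ol
Product: 10 (4S,5S)-4-bromo-5-chloro-1-iodo-4-methylcyclohex-1-ene
Conditions: TMSBr (1.5 equiv), CH2Cl2, −30 → 0 °C
Reagents that add atoms: bromotrimethylsilane, C[Si](C)(C)Br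
Why: SN1 substitution of the tertiary alcohol, in which the tertiary cation is bridged by the neighbouring axial chlorine so that bromide enters anti to chlorine on the face the oxygen left (retention), giving the trans-diaxial tertiary bromide/secondary chloride on a ring that has no acid-labile allylic carbinol yet.

**Step 8**
Reactants: 10 (4S,5S)-4-bromo-5-chloro-1-iodo-4-methylcyclohex-1-ene; 3 (R)-3-bromo-2,2-dimethylcyclopentan-1-one
Product: 12 (1R,3R)-3-bromo-1-[(4S,5S)-4-bromo-5-chloro-4-methylcyclohex-1-en-1-yl]-2,2-dimethylcyclopentan-1-ol, via alkenyllithium 11 (not isolated)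
Conditions: t-BuLi (2.0 equiv), Et2O/pentane, −100 °C, 10 min; then 3, LaCl3·2LiCl (1.0 equiv), THF, −78 °C; then H2O
Reagents that add atoms: none
Why: Iodine–lithium exchange at −100 °C outruns reaction at the alkyl halides and the LaCl3-activated ketone takes up the alkenyllithium in a 1,2-addition anti to the ring C–Br; the new carbinol centre (R, major) is erased in step 9.

**Step 9**
Reactants: 12 (1R,3R)-3-bromo-1-[(4S,5S)-4-bromo-5-chloro-4-methylcyclohex-1-en-1-yl]-2,2-dimethylcyclopentan-1-ol
Product: 13 (4R,6R,8S,9S)-4,9-dibromo-8-chloro-5,5,9-trimethylspiro[5.5]undecan-1-one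
Conditions: Co(salen) [salen = trans-N,N′-bis(3,5-di-tert-butylsalicylidene)cyclohexane-1,2-diaminate] (5 mol %, enantiomer giving the R spiro centre), N-fluoro-2,4,6-trimethylpyridinium triflate (1.5 equiv), PhSiH3 (1.2 equiv), acetone, −20 °C
Reagents that add atoms: none
Why: Proposed new method: the hydride of Co(salen) transfers H• to the alkene CH and leaves the tertiary radical next to the carbinol, which Co(salen) traps on the ring face away from the C–Cl; oxidation to the tetravalent-cobalt alkyl complex makes it a leaving group that the CMe2 ring carbon displaces with inversion in a semipinacol 1,2-shift (cyclopentanol to spiro cyclohexanone), entering equatorially and cis to chlorine on the chair with both halogens equatorial, so the spiro centre is set R without acid that would ionise the tertiary allylic alcohol; the closest known reaction type is the hydrogen-atom-transfer radical–polar crossover semipinacol of tertiary allylic alcohols with 1,1-disubstituted alkenes, not shown for ring expansion onto a trisubstituted cycloalkenyl carbon that creates a spiro quaternary stereocentre under catalyst face control.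

**Step 10**
Reactants: 13 (4R,6R,8S,9S)-4,9-dibromo-8-chloro-5,5,9-trimethylspiro[5.5]undecan-1-one
Product: 14 obtusane, (2R,6S,8S,9S)-2,9-dibromo-8-chloro-1,1,9-trimethyl-5-methylidenespiro[5.5]undecane
Conditions: Cp2Ti(μ-CH2)(μ-Cl)AlMe2 (Tebbe reagent, 2 equiv), pyridine (cat.), THF/toluene, −40 → 0 °C
Reagents that add atoms: Tebbe reagent, C[Al-]1(C)C[Ti]([Cl+]1)(C2C=CC=C2)C3C=CC=C3
Why: Tebbe methylenation (Cp2Ti=CH2 released from the reagent, [2+2] to an oxatitanacyclobutane, cycloreversion) converts the hindered ketone into the exocyclic alkene under non-basic conditions that spare the alkyl halides; no stereocentre is touched.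

**Compound list**
1 | 2-methylcyclopent-2-en-1-one | CC1=CCCC1=O | starting material
2 | (S)-1,2-dimethylcyclopent-2-en-1-ol | CC1=CCC[C@]1(C)O | intermediate
3 | (R)-3-bromo-2,2-dimethylcyclopentan-1-one | O=C1CC[C@@H](Br)C1(C)C | intermediate
4 | isoprene (2-methylbuta-1,3-diene) | C=CC(C)=C | starting material
5 | ethynyltrimethylsilane | C#C[Si](C)(C)C | starting material
6 | trimethyl(4-methylcyclohexa-1,4-dien-1-yl)silane | CC1=CCC(=CC1)[Si](C)(C)C | intermediate
7 | (1S,6R)-1-methyl-4-(trimethylsilyl)-7-oxabicyclo[4.1.0]hept-3-ene | C[Si](C)(C)C1=CC[C@]2(C)O[C@@H]2C1 | intermediate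
8 | (1S,6S)-6-chloro-1-methyl-4-(trimethylsilyl)cyclohex-3-en-1-ol | C[Si](C)(C)C1=CC[C@](C)(O)[C@@H](Cl)C1 | intermediate
9 | (1S,6S)-6-chloro-4-iodo-1-methylcyclohex-3-en-1-ol | IC1=CC[C@](C)(O)[C@@H](Cl)C1 | intermediate
10 | (4S,5S)-4-bromo-5-chloro-1-iodo-4-methylcyclohex-1-ene | IC1=CC[C@](C)(Br)[C@@H](Cl)C1 | intermediate
11 | [(4S,5S)-4-bromo-5-chloro-4-methylcyclohex-1-en-1-yl]lithium | [Li]C1=CC[C@](C)(Br)[C@@H](Cl)C1 | intermediate
12 | (1R,3R)-3-bromo-1-[(4S,5S)-4-bromo-5-chloro-4-methylcyclohex-1-en-1-yl]-2,2-dimethylcyclopentan-1-ol | O[C@@]1(C2=CC[C@](C)(Br)[C@@H](Cl)C2)CC[C@@H](Br)C1(C)C | intermediate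
13 | (4R,6R,8S,9S)-4,9-dibromo-8-chloro-5,5,9-trimethylspiro[5.5]undecan-1-one | O=C1CC[C@@H](Br)C(C)(C)[C@]12CC[C@](C)(Br)[C@@H](Cl)C2 | intermediate
14 | obtusane, (2R,6S,8S,9S)-2,9-dibromo-8-chloro-1,1,9-trimethyl-5-methylidenespiro[5.5]undecane | C=C1CC[C@@H](Br)C(C)(C)[C@]12CC[C@](C)(Br)[C@@H](Cl)C2 | target

**Step count**
Total steps: 10 (convergent). Longest linear sequence: 8 (steps 3 to 10).

**Steps most likely to fail**

Step 9 (the new ring expansion). Epoxide formation or capture on the wrong ring face may compete with the 1,2-shift. The fallback sets out from 12 and uses a halonium-triggered semipinacol, a known reaction of 1-cycloalkenyl cycloalkanols. N-iodosuccinimide in CH2Cl2 at −40 °C puts iodine on the alkene CH anti to the migrating carbon and gives (4R,6S,7R,9S,10S)-4,9-dibromo-10-chloro-7-iodo-5,5,9-trimethylspiro[5.5]undecan-1-one F1. Radical deiodination (Bu3SnH 1.05 equiv, Et3B/air, −78 °C; the secondary C–I bond is abstracted faster than the C–Br bonds) then comes back to the route at 13.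

Step 2 (methyl is a modest migrating group; bromo-epoxide and allylic bromide are possible side products). The fallback sets out from 1 and reaches the same ketone through an epoxide semipinacol and an inverting bromination. The enantiomeric ligand in the ZnMe2 addition gives (R)-1,2-dimethylcyclopent-2-en-1-ol F2. Hydroxyl-directed epoxidation (VO(acac)2, t-BuOOH) gives (1S,2R,5S)-1,2-dimethyl-6-oxabicyclo[3.1.0]hexan-2-ol F3. BF3·OEt2 triggers the 1,2-methyl shift onto the tertiary epoxide carbon and gives (S)-3-hydroxy-2,2-dimethylcyclopentan-1-one F4. Appel bromination with inversion (CBr4, P(n-Oct)3) comes back to the route at 3.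

Step 10 (very hindered ketone beside two quaternary carbons, with three alkyl halides present). The fallback sets out from 13 and uses a Peterson olefination. Me3SiCH2Li/CeCl3 at −78 °C adds to the carbonyl and gives (4R,6R,8S,9S)-4,9-dibromo-8-chloro-5,5,9-trimethyl-1-[(trimethylsilyl)methyl]spiro[5.5]undecan-1-ol (C1 epimers) F5. Acid-promoted elimination with catalytic p-TsOH·H2O in CH2Cl2 at 0 °C comes back to the route at 14.

**Further compounds**
F1 | step 9 | (4R,6S,7R,9S,10S)-4,9-dibromo-10-chloro-7-iodo-5,5,9-trimethylspiro[5.5]undecan-1-one | O=C1CC[C@@H](Br)C(C)(C)[C@]12[C@H](I)C[C@](C)(Br)[C@@H](Cl)C2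
F2 | step 2 | (R)-1,2-dimethylcyclopent-2-en-1-ol | CC1=CCC[C@@]1(C)O
F3 | step 2 | (1S,2R,5S)-1,2-dimethyl-6-oxabicyclo[3.1.0]hexan-2-ol | O[C@]1(C)CC[C@@H]2O[C@]12C
F4 | step 2 | (S)-3-hydroxy-2,2-dimethylcyclopentan-1-one | O=C1CC[C@H](O)C1(C)C
F5 | step 10 | (4R,6R,8S,9S)-4,9-dibromo-8-chloro-5,5,9-trimethyl-1-[(trimethylsilyl)methyl]spiro[5.5]undecan-1-ol (C1 epimers) | C[Si](C)(C)CC1(O)CC[C@@H](Br)C(C)(C)[C@]12CC[C@](C)(Br)[C@@H](Cl)C2
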